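**Plan**
Chain atoms are numbered C1 (benzylic CH2) to C16. The arene is joined through C1 to an E-trisubstituted olefin C2=C3 that carries CH3 on C3. After C5 is adjusted to the carbinol and the three hydroxyls are masked as silyl ethers, C1–C2 and C3–CH3 are therefore cut together: methylmetalation of a terminal alkyne C2≡C3, then benzyl coupling.
The alkyne is cut at C4–C5 (propargylation of an enal), at C5–C6 with C7–CH3 (an earlier alkyne methylalumination trapped by formaldehyde), at C8–C9 (allylic alkylation by a propargyl anion) and at C12–C13 (vinylogous aldol).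
Forward, the chain grows from C16 towards C2 (C13–C16 plus C9–C12, then C6–C8, C5, C2–C4) and is joined to the arene last; no ring is formed.
The arene piece comes from 2-hydroxy-3-methylbenzaldehyde by para-hydroxylation, silylation, reduction and chlorination.
C13 (R) is set by a catalyst-controlled vinylogous Mukaiyama aldol reaction, which also gives E C10=C11. E C6=C7 and E C2=C3 come from syn methylalumination. The C5 carbinol is made as an epimer mixture and erased by oxidation.

Key step: step 15

Assumption: the (R,R) bisphosphoramide is taken to direct the dienolate to the Re face of 3-methylbut-2-enal, which is the face that gives 13R. The configuration of 6 is to be checked by Mosher ester analysis, and the (S,S) catalyst is used instead if the sense proves opposite.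

**Route**

Step 1
Reactants: 1 methyl 3-methylbut-2-enoate
Product: 3 tert-butyl[(1-methoxy-3-methylbuta-1,3-dien-1-yl)oxy]dimethylsilane, via lithium dienolate 2 (not isolated)
Conditions: LiN(iPr)2, THF, −78 °C; TBSCl, DMPU, −78 °C → rt; distil
Reagents that add atoms: tert-butyldimethylsilyl chloride, CC(C)(C)[Si](C)(C)Cl
Why: Kinetic γ-deprotonation of the enoate gives the extended lithium dienolate, which is silylated on oxygen (silyl ketene acetal formation).

Step 2
Reactants: 3 silyl dienolate, 4 3-methylbut-2-enal
Product: 6 methyl (2E,5R)-5-hydroxy-3,7-dimethylocta-2,6-dienoate, via trichlorosilyl ether 5 (not isolated)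
Conditions: SiCl4 (1.1 equiv), (R,R) pentamethylene-linked bisphosphoramide from N,N′-dimethyl-1,1′-binaphthyl-2,2′-diamine (2 mol %), iPr2NEt (10 mol %), CH2Cl2, −78 °C; aq. NaHCO3
Reagents that add atoms: none
Why: In this catalytic enantioselective vinylogous Mukaiyama aldol reaction (Lewis-base activation of SiCl4) the phosphoramide-bound trichlorosilyl cation activates the enal, the dienolate should attack through its γ-carbon on the Re face under catalyst control to set C13 as R, and the s-trans dienolate should give the E enoate.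

Step 3
Reactants: 6 hydroxy ester
Product: 7 methyl (2E,5R)-5-(tert-butyldimethylsilyloxy)-3,7-dimethylocta-2,6-dienoate
Conditions: TBSCl, imidazole, DMF, rt
Reagents that add atoms: tert-butyldimethylsilyl chloride, CC(C)(C)[Si](C)(C)Cl
Why: Imidazole-promoted silylation of an unhindered secondary allylic alcohol is routine and leaves the stereocentre untouched.

Step 4
Reactants: 7 silyloxy ester
Product: 8 (2E,5R)-5-(tert-butyldimethylsilyloxy)-3,7-dimethylocta-2,6-dien-1-ol
Conditions: iBu2AlH (2.5 equiv), CH2Cl2, −78 °C; aq. Rochelle salt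
Reagents that add atoms: none
Why: iBu2AlH reduces the conjugated ester by 1,2-hydride delivery to the allylic alcohol without touching the olefin geometry or the silyl ether.

Step 5
Reactants: 8 allylic alcohol
Product: 10 (2E,5R)-1-bromo-5-(tert-butyldimethylsilyloxy)-3,7-dimethylocta-2,6-diene, via allylic mesylate 9 (not isolated)
Conditions: MsCl, Et3N, THF, −40 °C; then LiBr, THF, −40 → 0 °C; used crude
Reagents that add atoms: lithium bromide, [Li+].[Br-]
Why: Mesylation followed by SN2 displacement with bromide at low temperature is the standard, transposition-free way to primary E-allylic bromides of terpenoid type.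

Step 6
Reactants: 10 allylic bromide, 11 1-(trimethylsilyl)propyne
Product: 13 (5E,8R)-8-(tert-butyldimethylsilyloxy)-6,10-dimethyl-1-(trimethylsilyl)undeca-5,9-dien-1-yne, via lithiated silylpropyne 12 (not isolated)
Conditions: 11, n-BuLi, THF, −20 °C; then 10, −78 → −20 °C
Reagents that add atoms: none
Why: The silyl-capped propargyllithium alkylates the primary allylic bromide by SN2 at C9, the silyl group suppressing allenyl products and protecting the alkyne terminus (C8–C9 bond formation).

Step 7
Reactants: 13 silylalkyne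
Product: 14 (5E,8R)-8-(tert-butyldimethylsilyloxy)-6,10-dimethylundeca-5,9-dien-1-yne
Conditions: K2CO3 (cat.), MeOH, rt
Reagents that add atoms: none
Why: Base-catalysed methanolysis cleaves the C(sp)–Si bond selectively, the secondary silyl ether being stable to these conditions.

Step 8
Reactants: 14 terminal enyne, 15 trimethylaluminium
Product: 18 (2E,6E,9R)-9-(tert-butyldimethylsilyloxy)-3,7,11-trimethyldodeca-2,6,10-trien-1-ol, via alkenylalane 16 (not isolated), via lithium alkenylaluminate 17 (not isolated)
Conditions: 15 (2 equiv), Cp2ZrCl2 (25 mol %), CH2Cl2, 0 °C → rt; evaporate; n-BuLi, hexane/THF, 0 °C; (CH2O)n, rt; aq. NH4Cl/Rochelle salt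
Reagents that add atoms: formaldehyde (from paraformaldehyde), C=O
Why: Zirconium-catalysed syn methylalumination of the terminal alkyne (Negishi carboalumination) places CH3 on C7 and aluminium on C6, and the derived aluminate is hydroxymethylated by formaldehyde with retention, giving E C6=C7.

Step 9
Reactants: 18 allylic alcohol
Product: 19 (2E,6E,9R)-9-(tert-butyldimethylsilyloxy)-3,7,11-trimethyldodeca-2,6,10-trienal
Conditions: MnO2 (excess), CH2Cl2, rt
Reagents that add atoms: none
Why: MnO2 oxidises the primary allylic alcohol selectively to the enal under neutral conditions that preserve the E geometry and the silyl ether.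

Step 10
Reactants: 19 enal, 20 propargyl bromide
Product: 22 (5E,9E,12R)-12-(tert-butyldimethylsilyloxy)-6,10,14-trimethylpentadeca-5,9,13-trien-1-yn-4-ol (epimer mixture at the carbinol, C5 of the target), via allenylzinc bromide 21 (not isolated)
Conditions: Zn dust (activated), THF, 0 °C → rt; aq. NH4Cl
Reagents that add atoms: none
Why: In this Barbier-type propargylation the allenylzinc bromide adds 1,2 to the enal through an SE2′ transition state to give the homopropargylic alcohol; the new C5 centre is uncontrolled and is removed later by oxidation.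

Step 11
Reactants: 23 2-hydroxy-3-methylbenzaldehyde
Product: 25 2,5-dihydroxy-3-methylbenzaldehyde, via aryl sulfate 24 (not isolated)
Conditions: K2S2O8, aq. KOH, 0 °C → rt; then HCl, 90 °C
Reagents that add atoms: potassium peroxodisulfate, [K+].[K+].[O-]S(=O)(=O)OOS(=O)(=O)[O-]
Why: In the Elbs persulfate oxidation the phenolate attacks peroxodisulfate through the only free position para to the phenol oxygen (both ortho positions are substituted), and the aryl sulfate is hydrolysed by acid.

Step 12
Reactants: 25 dihydroxy aldehyde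
Product: 26 2,5-bis(tert-butyldimethylsilyloxy)-3-methylbenzaldehyde
Conditions: TBSCl (2.5 equiv), imidazole, DMF, rt
Reagents that add atoms: tert-butyldimethylsilyl chloride, CC(C)(C)[Si](C)(C)Cl
Why: Both phenols are silylated under standard imidazole conditions, which also prevents later oxidation of the hydroquinone.

Step 13
Reactants: 26 aldehyde
Product: 27 [2,5-bis(tert-butyldimethylsilyloxy)-3-methylphenyl]methanol
Conditions: iBu2AlH (1.1 equiv), CH2Cl2, −78 °C; aq. Rochelle salt
Reagents that add atoms: none
Why: Hydride reduction of the aldehyde at low temperature under non-basic conditions should avoid migration of the ortho silyl group to the benzylic oxygen and cleavage of the aryl silyl ethers.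

Step 14
Reactants: 27 benzylic alcohol
Product: 29 2,5-bis(tert-butyldimethylsilyloxy)-3-methylbenzyl chloride, via benzylic mesylate 28 (not isolated)
Conditions: MsCl, Et3N, CH2Cl2, 0 °C; then LiCl, THF, 0 °C → rt; used promptly
Reagents that add atoms: lithium chloride, [Li+].[Cl-]
Why: Mesylation and chloride displacement convert the electron-rich benzylic alcohol to the chloride under non-acidic conditions that keep the aryl silyl ethers.

Step 15
Reactants: 22 homopropargylic alcohol, 15 trimethylaluminium, 29 benzyl chloride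
Product: 31 (2E,6E,10E,13R)-1-[2,5-bis(tert-butyldimethylsilyloxy)-3-methylphenyl]-13-(tert-butyldimethylsilyloxy)-3,7,11,15-tetramethylhexadeca-2,6,10,14-tetraen-5-ol (C5 epimer mixture), via alkenylalane alkoxide 30 (not isolated)
Conditions: 15 (3.5 equiv), Cp2ZrCl2 (0.5 equiv), CH2Cl2, 0 °C → rt; evaporate volatiles; 29, Pd(PPh3)4 (5 mol %), THF, rt; aq. Rochelle salt
Reagents that add atoms: none
Why: The first equivalent of AlMe3 turns the C5 hydroxyl into its dimethylaluminium alkoxide, and the Zr–Al methylating species from Cp2ZrCl2 and AlMe3 then adds CH3 to C3 and metal to C2 of the terminal alkyne in a syn fashion, the alkenyl group ending on aluminium. After surplus AlMe3 is removed, zerovalent palladium inserts into the benzylic C–Cl bond of 29, the alkenyl group passes from aluminium to divalent palladium, and reductive elimination joins C1 to C2 with retention of olefin geometry. The closest known reaction type is zirconium-catalysed methylalumination of terminal alkynes followed by palladium-catalysed alkenylalane–benzyl halide cross-coupling (Negishi carboalumination and coupling), which is known to accept free homopropargylic alcohols as their aluminium alkoxides. No ring closes and no stereocentre is created; the only stereochemical element is the E geometry of C2=C3, fixed by syn addition and retentive coupling. The step needs terminal regioselectivity, reaction at the alkyne in preference to the three trisubstituted olefins, and coupling without olefin migration: the terminal alkyne is the only unhindered π-system open to carbometalation, the benzylpalladium intermediate has no β-hydrogen, and the base-free THF medium tempers the Lewis acidity of the aluminium species towards the benzylic chloride and the silyl ethers. The C5 epimers are carried together because the carbinol is oxidised in the next step.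

Step 16
Reactants: 31 C5 alcohol
Product: 32 (2E,6E,10E,13R)-1-[2,5-bis(tert-butyldimethylsilyloxy)-3-methylphenyl]-13-(tert-butyldimethylsilyloxy)-3,7,11,15-tetramethylhexadeca-2,6,10,14-tetraen-5-one
Conditions: Dess–Martin periodinane, NaHCO3, CH2Cl2, 0 °C
Reagents that add atoms: none
Why: Buffered Dess–Martin oxidation converts the secondary allylic alcohol to the enone rapidly under near-neutral conditions, which should keep the C2=C3 olefin out of conjugation, and it merges both C5 epimers into one compound.

Step 17
Reactants: 32 tris-silyl enone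
Product: 33 (2E,6E,10E,13R)-1-(2,5-dihydroxy-3-methylphenyl)-13-hydroxy-3,7,11,15-tetramethylhexadeca-2,6,10,14-tetraen-5-one (CNP0251818.3)
Conditions: Bu4NF/AcOH (1:1, excess), degassed THF, 0 °C → rt, argon; aq. Na2S2O4 wash
Reagents that add atoms: none
Why: Acetic acid-buffered fluoride desilylation should remove the two aryl silyl ethers quickly and the secondary C13 silyl ether more slowly, while the buffer keeps the medium too weakly basic to move C2=C3 into conjugation or to promote autoxidation of the hydroquinone.

**Compound list**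
1 | methyl 3-methylbut-2-enoate | COC(=O)C=C(C)C | starting material
2 | lithium 1-methoxy-3-methylbuta-1,3-dien-1-olate (not isolated) | C=C(C)C=C(OC)O[Li] | intermediate
3 | tert-butyl[(1-methoxy-3-methylbuta-1,3-dien-1-yl)oxy]dimethylsilane | C=C(C)C=C(OC)O[Si](C)(C)C(C)(C)C | intermediate
4 | 3-methylbut-2-enal | CC(C)=CC=O | starting material
5 | methyl (2E,5R)-3,7-dimethyl-5-(trichlorosilyloxy)octa-2,6-dienoate (not isolated) | CC(C)=C[C@H](O[Si](Cl)(Cl)Cl)C/C(C)=C/C(=O)OC | intermediate
6 | methyl (2E,5R)-5-hydroxy-3,7-dimethylocta-2,6-dienoate | CC(C)=C[C@H](O)C/C(C)=C/C(=O)OC | intermediate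
7 | methyl (2E,5R)-5-(tert-butyldimethylsilyloxy)-3,7-dimethylocta-2,6-dienoate | CC(C)=C[C@H](O[Si](C)(C)C(C)(C)C)C/C(C)=C/C(=O)OC | intermediate
8 | (2E,5R)-5-(tert-butyldimethylsilyloxy)-3,7-dimethylocta-2,6-dien-1-ol | CC(C)=C[C@H](O[Si](C)(C)C(C)(C)C)C/C(C)=C/CO | intermediate
9 | methanesulfonate of 8 (not isolated) | CC(C)=C[C@H](O[Si](C)(C)C(C)(C)C)C/C(C)=C/COS(C)(=O)=O | intermediate
10 | (2E,5R)-1-bromo-5-(tert-butyldimethylsilyloxy)-3,7-dimethylocta-2,6-diene | CC(C)=C[C@H](O[Si](C)(C)C(C)(C)C)C/C(C)=C/CBr | intermediate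
11 | 1-(trimethylsilyl)propyne | CC#C[Si](C)(C)C | starting material
12 | 3-lithio-1-(trimethylsilyl)propyne (not isolated) | [Li]CC#C[Si](C)(C)C | intermediate
13 | (5E,8R)-8-(tert-butyldimethylsilyloxy)-6,10-dimethyl-1-(trimethylsilyl)undeca-5,9-dien-1-yne | CC(C)=C[C@H](O[Si](C)(C)C(C)(C)C)C/C(C)=C/CCC#C[Si](C)(C)C | intermediate
14 | (5E,8R)-8-(tert-butyldimethylsilyloxy)-6,10-dimethylundeca-5,9-dien-1-yne | CC(C)=C[C@H](O[Si](C)(C)C(C)(C)C)C/C(C)=C/CCC#C | intermediate
15 | trimethylaluminium | C[Al](C)C | starting material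
16 | dimethyl[(1E,5E,8R)-8-(tert-butyldimethylsilyloxy)-2,6,10-trimethylundeca-1,5,9-trien-1-yl]aluminium (not isolated) | CC(C)=C[C@H](O[Si](C)(C)C(C)(C)C)C/C(C)=C/CC/C(C)=C/[Al](C)C | intermediate
17 | lithium butyl(dimethyl)[(1E,5E,8R)-8-(tert-butyldimethylsilyloxy)-2,6,10-trimethylundeca-1,5,9-trien-1-yl]aluminate (not isolated) | CC(C)=C[C@H](O[Si](C)(C)C(C)(C)C)C/C(C)=C/CC/C(C)=C/[Al-](C)(C)CCCC.[Li+] | intermediate
18 | (2E,6E,9R)-9-(tert-butyldimethylsilyloxy)-3,7,11-trimethyldodeca-2,6,10-trien-1-ol | CC(C)=C[C@H](O[Si](C)(C)C(C)(C)C)C/C(C)=C/CC/C(C)=C/CO | intermediate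
19 | (2E,6E,9R)-9-(tert-butyldimethylsilyloxy)-3,7,11-trimethyldodeca-2,6,10-trienal | CC(C)=C[C@H](O[Si](C)(C)C(C)(C)C)C/C(C)=C/CC/C(C)=C/C=O | intermediate
20 | propargyl bromide (3-bromoprop-1-yne) | C#CCBr | starting material
21 | allenylzinc bromide (not isolated) | C=C=C[Zn]Br | intermediate
22 | (5E,9E,12R)-12-(tert-butyldimethylsilyloxy)-6,10,14-trimethylpentadeca-5,9,13-trien-1-yn-4-ol, carbinol epimer mixture | CC(C)=C[C@H](O[Si](C)(C)C(C)(C)C)C/C(C)=C/CC/C(C)=C/C(O)CC#C | intermediate
23 | 2-hydroxy-3-methylbenzaldehyde | Cc1cccc(C=O)c1O | starting material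
24 | potassium 3-formyl-4-hydroxy-5-methylphenyl sulfate (not isolated) | Cc1cc(OS(=O)(=O)[O-])cc(C=O)c1O.[K+] | intermediate
25 | 2,5-dihydroxy-3-methylbenzaldehyde | Cc1cc(O)cc(C=O)c1O | intermediate
26 | 2,5-bis(tert-butyldimethylsilyloxy)-3-methylbenzaldehyde | Cc1cc(O[Si](C)(C)C(C)(C)C)cc(C=O)c1O[Si](C)(C)C(C)(C)C | intermediate
27 | [2,5-bis(tert-butyldimethylsilyloxy)-3-methylphenyl]methanol | Cc1cc(O[Si](C)(C)C(C)(C)C)cc(CO)c1O[Si](C)(C)C(C)(C)C | intermediate
28 | methanesulfonate of 27 (not isolated) | Cc1cc(O[Si](C)(C)C(C)(C)C)cc(COS(C)(=O)=O)c1O[Si](C)(C)C(C)(C)C | intermediate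
29 | 2,5-bis(tert-butyldimethylsilyloxy)-3-methylbenzyl chloride | ClCc1cc(O[Si](C)(C)C(C)(C)C)cc(C)c1O[Si](C)(C)C(C)(C)C | intermediate
30 | (E)-alkenyldimethylalane at C2 with CH3 on C3 and a dimethylaluminium alkoxide at C5, from 22 (not isolated) | CC(C)=C[C@H](O[Si](C)(C)C(C)(C)C)C/C(C)=C/CC/C(C)=C/C(O[Al](C)C)C/C(C)=C/[Al](C)C | intermediate
31 | (2E,6E,10E,13R)-1-[2,5-bis(tert-butyldimethylsilyloxy)-3-methylphenyl]-13-(tert-butyldimethylsilyloxy)-3,7,11,15-tetramethylhexadeca-2,6,10,14-tetraen-5-ol, C5 epimer mixture | CC(C)=C[C@H](O[Si](C)(C)C(C)(C)C)C/C(C)=C/CC/C(C)=C/C(O)C/C(C)=C/Cc1cc(O[Si](C)(C)C(C)(C)C)cc(C)c1O[Si](C)(C)C(C)(C)C | intermediate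
32 | (2E,6E,10E,13R)-1-[2,5-bis(tert-butyldimethylsilyloxy)-3-methylphenyl]-13-(tert-butyldimethylsilyloxy)-3,7,11,15-tetramethylhexadeca-2,6,10,14-tetraen-5-one | CC(C)=C[C@H](O[Si](C)(C)C(C)(C)C)C/C(C)=C/CC/C(C)=C/C(=O)C/C(C)=C/Cc1cc(O[Si](C)(C)C(C)(C)C)cc(C)c1O[Si](C)(C)C(C)(C)C | intermediate
33 | (2E,6E,10E,13R)-1-(2,5-dihydroxy-3-methylphenyl)-13-hydroxy-3,7,11,15-tetramethylhexadeca-2,6,10,14-tetraen-5-one | CC(C)=C[C@H](O)C/C(C)=C/CC/C(C)=C/C(=O)C/C(C)=C/Cc1cc(O)cc(C)c1O | target

**Step count**
Total steps: 17. Longest linear sequence: 13 steps (steps 1–10, then 15–17); the arene branch is steps 11–14.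

**Steps most likely to fail**

Step 15. The alkenyl group may transfer only slowly from the alkoxide-chelated alane to palladium, residual methylaluminium species may instead methylate the benzylpalladium intermediate, and the Lewis-acidic medium may ionise the electron-rich benzylic chloride. The fallback sets out from 22 and 29 and returns at 31, forming the same two bonds with reversed polarity at C1 and C2. Alkyne 22 would undergo the same zirconium-catalysed methylalumination with 15, but the alane would be quenched with I2 in THF at −30 °C to give, after isolation, (1E,5E,9E,12R)-12-(tert-butyldimethylsilyloxy)-1-iodo-2,6,10,14-tetramethylpentadeca-1,5,9,13-tetraen-4-ol F1. Chloride 29 would be converted with Zn dust and LiCl in THF into [2,5-bis(tert-butyldimethylsilyloxy)-3-methylbenzyl]zinc chloride F2. Negishi cross-coupling of F1 with F2 (Pd(OAc)2, SPhos, THF, rt, conditions that tolerate a free hydroxyl) would then give 31.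

Step 2. Facial discrimination of the small, β,β-disubstituted enal may be insufficient, and γ-regioselectivity or E geometry may erode. The fallback sets out from 3 and 4 and returns at 6, moving stereocontrol from C–C bond formation to a ketone reduction. A BF3·OEt2-mediated vinylogous Mukaiyama aldol reaction in CH2Cl2 at −78 °C would give racemic methyl (2E)-5-hydroxy-3,7-dimethylocta-2,6-dienoate F3. Dess–Martin oxidation would give methyl (2E)-3,7-dimethyl-5-oxoocta-2,6-dienoate F4. CBS reduction of F4 with (S)-2-methyl-CBS-oxazaborolidine and catecholborane in toluene at −78 °C, the 2-methylprop-1-enyl group acting as the large substituent, should deliver the 5R alcohol 6.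

Step 17. Fluoride basicity may move the C2=C3 double bond into conjugation with the C5 ketone, the liberated hydroquinone may autoxidise, and cleavage at the C13 silyl ether may stay incomplete. The fallback sets out from 32 and returns at 33 by way of the base-insensitive quinone. KHF2 in MeOH at rt would cleave only the two aryl silyl ethers to give (2E,6E,10E,13R)-13-(tert-butyldimethylsilyloxy)-1-(2,5-dihydroxy-3-methylphenyl)-3,7,11,15-tetramethylhexadeca-2,6,10,14-tetraen-5-one F5. Ag2O in Et2O would oxidise F5 to 2-[(2E,6E,10E,13R)-13-(tert-butyldimethylsilyloxy)-3,7,11,15-tetramethyl-5-oxohexadeca-2,6,10,14-tetraen-1-yl]-6-methyl-1,4-benzoquinone F6. HF·pyridine in THF/pyridine would remove the C13 silyl ether to give 2-[(2E,6E,10E,13R)-13-hydroxy-3,7,11,15-tetramethyl-5-oxohexadeca-2,6,10,14-tetraen-1-yl]-6-methyl-1,4-benzoquinone F7. Reduction of F7 with aqueous Na2S2O4 in a two-phase system with Et2O would give 33.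

**Further compounds**
F1 | step 15 | (1E,5E,9E,12R)-12-(tert-butyldimethylsilyloxy)-1-iodo-2,6,10,14-tetramethylpentadeca-1,5,9,13-tetraen-4-ol, C4 epimer mixture | CC(C)=C[C@H](O[Si](C)(C)C(C)(C)C)C/C(C)=C/CC/C(C)=C/C(O)C/C(C)=C/I
F2 | step 15 | [2,5-bis(tert-butyldimethylsilyloxy)-3-methylbenzyl]zinc chloride | Cl[Zn]Cc1cc(O[Si](C)(C)C(C)(C)C)cc(C)c1O[Si](C)(C)C(C)(C)C
F3 | step 2 | racemic methyl (2E)-5-hydroxy-3,7-dimethylocta-2,6-dienoate | CC(C)=CC(O)C/C(C)=C/C(=O)OC
F4 | step 2 | methyl (2E)-3,7-dimethyl-5-oxoocta-2,6-dienoate | CC(C)=CC(=O)C/C(C)=C/C(=O)OC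
F5 | step 17 | (2E,6E,10E,13R)-13-(tert-butyldimethylsilyloxy)-1-(2,5-dihydroxy-3-methylphenyl)-3,7,11,15-tetramethylhexadeca-2,6,10,14-tetraen-5-one | CC(C)=C[C@H](O[Si](C)(C)C(C)(C)C)C/C(C)=C/CC/C(C)=C/C(=O)C/C(C)=C/Cc1cc(O)cc(C)c1O
F6 | step 17 | 2-[(2E,6E,10E,13R)-13-(tert-butyldimethylsilyloxy)-3,7,11,15-tetramethyl-5-oxohexadeca-2,6,10,14-tetraen-1-yl]-6-methyl-1,4-benzoquinone | CC(C)=C[C@H](O[Si](C)(C)C(C)(C)C)C/C(C)=C/CC/C(C)=C/C(=O)C/C(C)=C/CC1=CC(=O)C=C(C)C1=O
F7 | step 17 | 2-[(2E,6E,10E,13R)-13-hydroxy-3,7,11,15-tetramethyl-5-oxohexadeca-2,6,10,14-tetraen-1-yl]-6-methyl-1,4-benzoquinone | CC(C)=C[C@H](O)C/C(C)=C/CC/C(C)=C/C(=O)C/C(C)=C/CC1=CC(=O)C=C(C)C1=O
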